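**Plan**

1. Numbering: xanthanolide numbers; unprimed = dienone half (spiro carbon C11, its ring CH2 neighbour C13, lactone carbonyl C12), primed = hydroxylated half.
2. Retrosynthetic cuts, in order: C11'=C13' (elimination from a CH2OH mask); C1=C5 and C2=C3 of the lower ring (enyne ring closure, cross-metathesis); lactone bond C12–O(C8), moved back to C12–O(C1') (acyl transfer); C11–C13 and C1'–C5' together (retro-[4+2] to a 2-pyrone); pyrone O–C1' and C2'–C3' (lactonisation, Sonogashira); both halves then fall back to one aldol adduct.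
3. Enabling feature: in the cyclohexene ring C1'–C2'=C3'–C11–C13–C5' the C1' hydroxyl and the C12 carboxyl are cis and 1,4 across the C2'=C3' bond. The ring is therefore a ring-opened 2-oxabicyclo[2.2.2]oct-5-en-3-one, the adduct of a 2-pyrone (O, C12, C11, C3', C2', C1') and the alkene C13=C5'.
4. Forward ring order: upper γ-lactone, then 2-pyrone, then cyclohexene and upper cycloheptane in one cycloaddition, then lower γ-lactone (acyl transfer), then lower cycloheptadiene (enyne metathesis), then the methylene.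
5. Stereochemistry: C10 and C10' from one Rh-catalysed conjugate alkynylation; C7, C8 and C7' from one Evans syn-aldol; C8' by SN2 inversion; C1', C5' and C11 in the cycloaddition (allylic strain at C11–C7, trans-lactone tether).

Key step: step 17

Remark: the DTBM-SEGPHOS antipode of step 1 is taken as the one that gives the 3S aldehyde, and the configuration written at the hydroxymethyl-bearing carbon of 22–32 and left open at C2 of 16 is of no consequence because both carbons become trigonal.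

**Route**

Step 1
Reactants: 1 (E)-but-2-enal; 2 ethynyltri(propan-2-yl)silane
Product: 3 (3S)-3-methyl-5-[tri(propan-2-yl)silyl]pent-4-ynal
Conditions: [Rh(OAc)(C2H4)2]2 (2.5 mol %), DTBM-SEGPHOS (antipode giving 3S), MeOH, 40 °C
Reagents that add atoms: none
Why: Rhodium-catalysed asymmetric conjugate alkynylation of an enal should add the alkynyl group 1,4, the bulky silyl group suppressing alkyne dimerisation and the chiral bisphosphine setting C3 (the later C10 and C10').

Step 2
Reactants: 4 (4R)-4-benzyl-1,3-oxazolidin-2-one; 5 pent-4-enoyl chloride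
Product: 6 (4R)-4-benzyl-3-(pent-4-enoyl)-1,3-oxazolidin-2-one
Conditions: n-BuLi, THF, −78 °C; then 5, −78 to 0 °C
Reagents that add atoms: none
Why: N-Acylation of the lithiated oxazolidinone with the acid chloride (Evans imide formation) should be clean and creates no stereocentre.

Step 3
Reactants: 6 (4R)-4-benzyl-3-(pent-4-enoyl)-1,3-oxazolidin-2-one; 3 (3S)-3-methyl-5-[tri(propan-2-yl)silyl]pent-4-ynal
Product: 7 (4R)-4-benzyl-3-[(2R,3S,5S)-3-hydroxy-5-methyl-2-(prop-2-en-1-yl)-7-[tri(propan-2-yl)silyl]hept-6-ynoyl]-1,3-oxazolidin-2-one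
Conditions: Bu2BOTf, i-Pr2NEt, CH2Cl2, −78 to 0 °C; then 3, −78 to 0 °C; pH 7 buffer, MeOH, H2O2
Reagents that add atoms: none
Why: Evans syn-aldol reaction: the (Z)-boron enolate reacts through a chair Zimmerman–Traxler transition state on the face opposite the benzyl group, so the (R)-auxiliary should set 2R,3S (the later C7 and C8) independently of the remote C5 centre.

Step 4
Reactants: 7 syn-aldol adduct
Product: 8 (4R)-4-benzyl-3-[(2R,3S,5S)-3-[(tert-butyldimethylsilyl)oxy]-5-methyl-2-(prop-2-en-1-yl)-7-[tri(propan-2-yl)silyl]hept-6-ynoyl]-1,3-oxazolidin-2-one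
Conditions: TBSOTf, 2,6-lutidine, CH2Cl2, −78 to 0 °C
Reagents that add atoms: tert-butyldimethylsilyl trifluoromethanesulfonate, CC(C)(C)[Si](C)(C)OS(=O)(=O)C(F)(F)F
Why: Silylation of the secondary alcohol with the silyl triflate protects the later C8–OH for the enolate chemistry ahead and blocks retro-aldol cleavage; no stereocentre is affected.

Step 5
Reactants: 8 silylated imide
Product: 10 (2R,3S,5S)-3-[(tert-butyldimethylsilyl)oxy]-5-methyl-2-(prop-2-en-1-yl)-7-[tri(propan-2-yl)silyl]hept-6-ynoic acid, via peroxy acid 9 (not isolated)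
Conditions: LiOH, H2O2, THF–H2O, 0 °C; then Na2SO3; HCl to pH 3
Reagents that add atoms: hydrogen peroxide, OO
Why: Hydroperoxide cleavage of the Evans imide attacks the exocyclic carbonyl selectively and the peroxy acid is reduced by sulfite, so the acid should form without epimerisation at C2.

Step 6
Reactants: 10 silyloxy acid
Product: 12 (3R,4S,6S)-4-[(tert-butyldimethylsilyl)oxy]-1-diazo-6-methyl-3-(prop-2-en-1-yl)-8-[tri(propan-2-yl)silyl]oct-7-yn-2-one, via mixed carbonic anhydride 11 (not isolated)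
Conditions: i-BuOCOCl, Et3N, THF, −15 °C; then CH2N2, Et2O, 0 °C to rt
Reagents that add atoms: diazomethane, C=[N+]=[N-]
Why: First stage of the Arndt–Eistert homologation: the mixed anhydride acylates diazomethane to the α-diazoketone under neutral conditions that spare the silyl ether and the α-stereocentre.

Step 7
Reactants: 12 diazoketone
Product: 14 tert-butyl (3S,4S,6S)-4-[(tert-butyldimethylsilyl)oxy]-6-methyl-3-(prop-2-en-1-yl)-8-[tri(propan-2-yl)silyl]oct-7-ynoate, via ketene 13 (not isolated)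
Conditions: PhCO2Ag (10 mol %), Et3N, t-BuOH–THF, rt, dark
Reagents that add atoms: tert-butanol, CC(C)(C)O
Why: Silver-promoted Wolff rearrangement: the C3 carbon migrates with retention to a ketene that tert-butanol traps, so the chain gains the carbon that becomes the spiro carbon C11.

Step 8
Reactants: 14 tert-butyl ester; 15 methyl 2,2-dimethoxypropanoate
Product: 16 tert-butyl (3S,4S,6S)-4-[(tert-butyldimethylsilyl)oxy]-2-(2,2-dimethoxypropanoyl)-6-methyl-3-(prop-2-en-1-yl)-8-[tri(propan-2-yl)silyl]oct-7-ynoate (C2 epimers)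
Conditions: LiN(i-Pr)2 (2.2 equiv), THF, −78 °C; then 15, −78 to −30 °C; NH4Cl
Reagents that add atoms: none
Why: Crossed Claisen condensation of the ester enolate with a non-enolisable, inductively activated ester should give the β-keto ester, the second equivalent of base removing the acidic C2–H and driving the reaction.

Step 9
Reactants: 16 β-keto ester
Product: 17 tert-butyl (2Z)-2-[(4S,5S,7S)-5-[(tert-butyldimethylsilyl)oxy]-7-methyl-9-[tri(propan-2-yl)silyl]non-1-en-8-yn-4-yl]-4,4-dimethoxy-3-[(trifluoromethanesulfonyl)oxy]pent-2-enoate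
Conditions: NaH, THF, 0 °C; then PhNTf2, 0 °C to rt
Reagents that add atoms: N-phenylbis(trifluoromethanesulfonimide), O=S(=O)(N(c1ccccc1)S(=O)(=O)C(F)(F)F)C(F)(F)F
Why: O-Sulfonylation of the chelated sodium enolate of the β-keto ester should give the Z enol triflate (ester and triflate cis), the geometry the later lactonisation needs.

Step 10
Reactants: 14 tert-butyl ester
Product: 18 tert-butyl (3S,4S,6S)-4-hydroxy-6-methyl-3-(prop-2-en-1-yl)-8-[tri(propan-2-yl)silyl]oct-7-ynoate
Conditions: HF·pyridine, pyridine, THF, 0 °C to rt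
Reagents that add atoms: none
Why: Acidic fluoride cleaves the O–Si bond of the secondary silyl ether but not the C–Si bond of the alkyne (chemoselective desilylation), and the tert-butyl ester resists lactonisation, so the free carbinol is available for inversion.

Step 11
Reactants: 18 hydroxy ester
Product: 19 tert-butyl (3S,4S,6S)-4-(methanesulfonyloxy)-6-methyl-3-(prop-2-en-1-yl)-8-[tri(propan-2-yl)silyl]oct-7-ynoate
Conditions: MsCl, Et3N, CH2Cl2, 0 °C
Reagents that add atoms: methanesulfonyl chloride, CS(=O)(=O)Cl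
Why: Sulfonylation of the secondary alcohol (mesylate formation) turns C4–O into a leaving group with retention.

Step 12
Reactants: 19 mesylate
Product: 21 (4S,5R)-5-[(2S)-2-methyl-4-[tri(propan-2-yl)silyl]but-3-yn-1-yl]-4-(prop-2-en-1-yl)oxolan-2-one, via mesyloxy acid 20 (not isolated)
Conditions: CF3CO2H, CH2Cl2, 0 °C; evaporate; then Cs2CO3, DMF, rt to 40 °C
Reagents that add atoms: none
Why: Acidolysis of the tert-butyl ester and intramolecular SN2 O-alkylation of the cesium carboxylate (5-exo-tet lactonisation) should invert C4, which sets C8' and gives the trans-4,5-disubstituted lactone.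

Step 13
Reactants: 21 trans-lactone
Product: 22 (3R,4S,5R)-3-(hydroxymethyl)-5-[(2S)-2-methyl-4-[tri(propan-2-yl)silyl]but-3-yn-1-yl]-4-(prop-2-en-1-yl)oxolan-2-one
Conditions: LiN(i-Pr)2, THF, −78 °C; then CH2O (gas, from paraformaldehyde), −78 to −40 °C
Reagents that add atoms: formaldehyde, C=O
Why: Aldol reaction of the lactone lithium enolate with formaldehyde should occur anti to the C4 allyl group; the hydroxymethyl group is the masked C13' methylene, which cannot act as a dienophile.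

Step 14
Reactants: 22 hydroxymethyl lactone
Product: 23 (3R,4S,5R)-3-(hydroxymethyl)-5-[(2S)-2-methylbut-3-yn-1-yl]-4-(prop-2-en-1-yl)oxolan-2-one
Conditions: Bu4NF, AcOH (1:1), THF, rt
Reagents that add atoms: none
Why: Fluoride-induced protodesilylation of the alkynylsilane, buffered with acetic acid to spare the β-hydroxy lactone, frees the terminal alkyne for coupling.

Step 15
Reactants: 17 enol triflate; 23 alkynyl lactone
Product: 24 tert-butyl (2E,6S)-2-[(4S,5S,7S)-5-[(tert-butyldimethylsilyl)oxy]-7-methyl-9-[tri(propan-2-yl)silyl]non-1-en-8-yn-4-yl]-3-(1,1-dimethoxyethyl)-7-[(2R,3S,4R)-4-(hydroxymethyl)-5-oxo-3-(prop-2-en-1-yl)oxolan-2-yl]-6-methylhept-2-en-4-ynoate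
Conditions: Pd(PPh3)4 (5 mol %), CuI (10 mol %), i-Pr2NEt, DMF, rt
Reagents that add atoms: none
Why: Sonogashira coupling of the enol triflate with the terminal alkyne should form C2'–C3' with retention of the double-bond geometry and joins the two halves without touching the silyl groups, the lactone or the ketal.

Step 16
Reactants: 24 enynoate
Product: 26 4-acetyl-3-[(4S,5S,7S)-5-[(tert-butyldimethylsilyl)oxy]-7-methyl-9-[tri(propan-2-yl)silyl]non-1-en-8-yn-4-yl]-6-[(2S)-1-[(2R,3S,4R)-4-(hydroxymethyl)-5-oxo-3-(prop-2-en-1-yl)oxolan-2-yl]propan-2-yl]-2H-pyran-2-one, via ketal pyrone 25 (not isolated)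
Conditions: (Ph3P)AuNTf2 (5 mol %), CH2Cl2, rt; then PPTS, acetone–H2O, 40 °C
Reagents that add atoms: water, O
Why: Gold-catalysed 6-endo-dig attack of the ester carbonyl oxygen on the cis alkyne with loss of 2-methylpropene (cycloisomerisation of a tert-butyl alkynoate to a 2-pyrone), then mild ketal hydrolysis, should give the 4-acetyl-2-pyrone; the ketal keeps the ketone from furan formation during the gold step.

Step 17
Reactants: 26 tethered 2-pyrone
Product: 27 bridged-lactone cycloadduct (2-oxabicyclo[2.2.2]oct-5-en-3-one fused at C1'–C5' to the new cycloheptane)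
Conditions: toluene (0.005 M), BHT (cat.), 120 °C, sealed tube
Reagents that add atoms: none
Why: Thermal, concerted but asynchronous [4+2] cycloaddition in which the electron-poor 2-pyrone (diene C11=C3'–C2'=C1', carrying the ring carbonyl and the C3' acetyl group) adds across the tethered unactivated alkene C13=C5', forming C11–C13 and C1'–C5' and leaving the C2'=C3' double bond and the C12(=O)–O–C1' lactone as the bridge of a 2-oxabicyclo[2.2.2]oct-5-en-3-one. The closest known reaction type is the intramolecular Diels–Alder reaction of 2-pyrones with tethered alkenes, whose bicyclic lactone adducts are isolable below the temperature of CO2 loss. The cyclohexene ring is closed by the cycloaddition itself (both new bonds), and the cycloheptane ring is closed in the fused mode through the five-atom tether C10'–C9'–C8'–C7'–C6' that links pyrone carbon C1' to the internal alkene carbon C5'. C1' and C11 are tied cis by the lactone bridge and their sense is set by the pyrone face: allylic 1,3-strain holds C7–H in the pyrone plane next to the acetyl group, so the silyloxy-bearing C8 branch blocks one face and only the allyl CH2 lies on the other, and that open face is also compatible with a chair-like tether that keeps the trans-lactone bonds and the C10' methyl equatorial. C5' follows from the tether folding under the C2'=C3' side (cis ring fusion), the only mode that keeps this chair on that face. The step needs chemoselectivity for the five-atom-tethered alkene (the alkyne is capped by the bulky silyl group, the C7 allyl group hangs on a two-atom tether, the upper methylene is masked as CH2OH), fused rather than bridged closure (set by tether length) and retention of CO2 (temperature held at 120 °C).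

Step 18
Reactants: 27 cycloadduct
Product: 29 spiro-lactone diol enyne (C12–O–C8 γ-lactone; free C1'–OH and C13'–OH; terminal alkyne), via hydroxy bridged lactone 28 (not isolated)
Conditions: Bu4NF (3 equiv), THF, 0 °C to rt; NH4Cl
Reagents that add atoms: none
Why: Fluoride removes both silyl groups and the C8 alkoxide, held cis and γ to the bridging carbonyl C12, should attack it in a 5-exo-trig acyl transfer (translactonisation) that opens the strained bicyclic lactone, forms the cis-fused γ-lactone of the lower half and releases the tertiary C1' alcohol, no stereocentre being touched.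

Step 19
Reactants: 29 spiro-lactone diol enyne; 30 but-3-en-2-one
Product: 31 13'-hydroxy-11',13'-dihydro derivative of the target (11'R)
Conditions: second-generation Hoveyda–Grubbs catalyst (10 mol %), 30 (5 equiv), CH2Cl2, 40 °C
Reagents that add atoms: none
Why: Domino ring-closing enyne metathesis and cross-metathesis with the vinyl ketone, a sequence with precedent on cis-fused xanthanolide lactones, should close the lower seven-membered ring to the 1-vinylcycloheptene and extend it to the E dienone; the trisubstituted enone is inert.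

Step 20
Reactants: 31 hydroxymethyl precursor
Product: 33 CNP0168949.5 (target), via primary mesylate 32 (not isolated)
Conditions: MsCl, Et3N, CH2Cl2, 0 °C; then DBU, rt
Reagents that add atoms: none
Why: Selective mesylation of the primary alcohol and E1cB elimination with DBU (β-elimination of a β-sulfonyloxy lactone) should unveil the α-methylene lactone, the tertiary alcohol being too hindered to react.

**Compound list**

1 | (E)-but-2-enal | C/C=C/C=O | starting material
2 | ethynyltri(propan-2-yl)silane | C#C[Si](C(C)C)(C(C)C)C(C)C | starting material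
3 | (3S)-3-methyl-5-[tri(propan-2-yl)silyl]pent-4-ynal | O=CC[C@H](C)C#C[Si](C(C)C)(C(C)C)C(C)C | intermediate
4 | (4R)-4-benzyl-1,3-oxazolidin-2-one | O=C1OC[C@@H](Cc2ccccc2)N1 | starting material
5 | pent-4-enoyl chloride | C=CCCC(=O)Cl | starting material
6 | (4R)-4-benzyl-3-(pent-4-enoyl)-1,3-oxazolidin-2-one | O=C1OC[C@@H](Cc2ccccc2)N1C(=O)CCC=C | intermediate
7 | (4R)-4-benzyl-3-[(2R,3S,5S)-3-hydroxy-5-methyl-2-(prop-2-en-1-yl)-7-[tri(propan-2-yl)silyl]hept-6-ynoyl]-1,3-oxazolidin-2-one | O=C1OC[C@@H](Cc2ccccc2)N1C(=O)[C@H](CC=C)[C@@H](O)C[C@H](C)C#C[Si](C(C)C)(C(C)C)C(C)C | intermediate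
8 | (4R)-4-benzyl-3-[(2R,3S,5S)-3-[(tert-butyldimethylsilyl)oxy]-5-methyl-2-(prop-2-en-1-yl)-7-[tri(propan-2-yl)silyl]hept-6-ynoyl]-1,3-oxazolidin-2-one | O=C1OC[C@@H](Cc2ccccc2)N1C(=O)[C@H](CC=C)[C@@H](O[Si](C)(C)C(C)(C)C)C[C@H](C)C#C[Si](C(C)C)(C(C)C)C(C)C | intermediate
9 | (2R,3S,5S)-3-[(tert-butyldimethylsilyl)oxy]-5-methyl-2-(prop-2-en-1-yl)-7-[tri(propan-2-yl)silyl]hept-6-yneperoxoic acid (not isolated) | OOC(=O)[C@H](CC=C)[C@@H](O[Si](C)(C)C(C)(C)C)C[C@H](C)C#C[Si](C(C)C)(C(C)C)C(C)C | intermediate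
10 | (2R,3S,5S)-3-[(tert-butyldimethylsilyl)oxy]-5-methyl-2-(prop-2-en-1-yl)-7-[tri(propan-2-yl)silyl]hept-6-ynoic acid | OC(=O)[C@H](CC=C)[C@@H](O[Si](C)(C)C(C)(C)C)C[C@H](C)C#C[Si](C(C)C)(C(C)C)C(C)C | intermediate
11 | mixed anhydride of 10 with 2-methylpropyl hydrogen carbonate (not isolated) | CC(C)COC(=O)OC(=O)[C@H](CC=C)[C@@H](O[Si](C)(C)C(C)(C)C)C[C@H](C)C#C[Si](C(C)C)(C(C)C)C(C)C | intermediate
12 | (3R,4S,6S)-4-[(tert-butyldimethylsilyl)oxy]-1-diazo-6-methyl-3-(prop-2-en-1-yl)-8-[tri(propan-2-yl)silyl]oct-7-yn-2-one | [N-]=[N+]=CC(=O)[C@H](CC=C)[C@@H](O[Si](C)(C)C(C)(C)C)C[C@H](C)C#C[Si](C(C)C)(C(C)C)C(C)C | intermediate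
13 | (3S,4S,6S)-4-[(tert-butyldimethylsilyl)oxy]-6-methyl-3-(prop-2-en-1-yl)-8-[tri(propan-2-yl)silyl]oct-1-en-7-yn-1-one, the ketene (not isolated) | O=C=C[C@H](CC=C)[C@@H](O[Si](C)(C)C(C)(C)C)C[C@H](C)C#C[Si](C(C)C)(C(C)C)C(C)C | intermediate
14 | tert-butyl (3S,4S,6S)-4-[(tert-butyldimethylsilyl)oxy]-6-methyl-3-(prop-2-en-1-yl)-8-[tri(propan-2-yl)silyl]oct-7-ynoate | CC(C)(C)OC(=O)C[C@H](CC=C)[C@@H](O[Si](C)(C)C(C)(C)C)C[C@H](C)C#C[Si](C(C)C)(C(C)C)C(C)C | intermediate
15 | methyl 2,2-dimethoxypropanoate | COC(=O)C(C)(OC)OC | starting material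
16 | tert-butyl (3S,4S,6S)-4-[(tert-butyldimethylsilyl)oxy]-2-(2,2-dimethoxypropanoyl)-6-methyl-3-(prop-2-en-1-yl)-8-[tri(propan-2-yl)silyl]oct-7-ynoate (C2 epimers) | CC(C)(C)OC(=O)C(C(=O)C(C)(OC)OC)[C@H](CC=C)[C@@H](O[Si](C)(C)C(C)(C)C)C[C@H](C)C#C[Si](C(C)C)(C(C)C)C(C)C | intermediate
17 | tert-butyl (2Z)-2-[(4S,5S,7S)-5-[(tert-butyldimethylsilyl)oxy]-7-methyl-9-[tri(propan-2-yl)silyl]non-1-en-8-yn-4-yl]-4,4-dimethoxy-3-[(trifluoromethanesulfonyl)oxy]pent-2-enoate | CC(C)(C)OC(=O)/C([C@H](CC=C)[C@@H](O[Si](C)(C)C(C)(C)C)C[C@H](C)C#C[Si](C(C)C)(C(C)C)C(C)C)=C(\OS(=O)(=O)C(F)(F)F)C(C)(OC)OC | intermediate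
18 | tert-butyl (3S,4S,6S)-4-hydroxy-6-methyl-3-(prop-2-en-1-yl)-8-[tri(propan-2-yl)silyl]oct-7-ynoate | CC(C)(C)OC(=O)C[C@H](CC=C)[C@@H](O)C[C@H](C)C#C[Si](C(C)C)(C(C)C)C(C)C | intermediate
19 | tert-butyl (3S,4S,6S)-4-(methanesulfonyloxy)-6-methyl-3-(prop-2-en-1-yl)-8-[tri(propan-2-yl)silyl]oct-7-ynoate | CC(C)(C)OC(=O)C[C@H](CC=C)[C@@H](OS(C)(=O)=O)C[C@H](C)C#C[Si](C(C)C)(C(C)C)C(C)C | intermediate
20 | (3S,4S,6S)-4-(methanesulfonyloxy)-6-methyl-3-(prop-2-en-1-yl)-8-[tri(propan-2-yl)silyl]oct-7-ynoic acid (not isolated) | OC(=O)C[C@H](CC=C)[C@@H](OS(C)(=O)=O)C[C@H](C)C#C[Si](C(C)C)(C(C)C)C(C)C | intermediate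
21 | (4S,5R)-5-[(2S)-2-methyl-4-[tri(propan-2-yl)silyl]but-3-yn-1-yl]-4-(prop-2-en-1-yl)oxolan-2-one | O=C1O[C@H](C[C@H](C)C#C[Si](C(C)C)(C(C)C)C(C)C)[C@@H](CC=C)C1 | intermediate
22 | (3R,4S,5R)-3-(hydroxymethyl)-5-[(2S)-2-methyl-4-[tri(propan-2-yl)silyl]but-3-yn-1-yl]-4-(prop-2-en-1-yl)oxolan-2-one | O=C1O[C@H](C[C@H](C)C#C[Si](C(C)C)(C(C)C)C(C)C)[C@@H](CC=C)[C@@H]1CO | intermediate
23 | (3R,4S,5R)-3-(hydroxymethyl)-5-[(2S)-2-methylbut-3-yn-1-yl]-4-(prop-2-en-1-yl)oxolan-2-one | O=C1O[C@H](C[C@H](C)C#C)[C@@H](CC=C)[C@@H]1CO | intermediate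
24 | tert-butyl (2E,6S)-2-[(4S,5S,7S)-5-[(tert-butyldimethylsilyl)oxy]-7-methyl-9-[tri(propan-2-yl)silyl]non-1-en-8-yn-4-yl]-3-(1,1-dimethoxyethyl)-7-[(2R,3S,4R)-4-(hydroxymethyl)-5-oxo-3-(prop-2-en-1-yl)oxolan-2-yl]-6-methylhept-2-en-4-ynoate | CC(C)(C)OC(=O)/C([C@H](CC=C)[C@@H](O[Si](C)(C)C(C)(C)C)C[C@H](C)C#C[Si](C(C)C)(C(C)C)C(C)C)=C(\C#C[C@@H](C)C[C@H]1OC(=O)[C@@H](CO)[C@@H]1CC=C)C(C)(OC)OC | intermediate
25 | 3-[(4S,5S,7S)-5-[(tert-butyldimethylsilyl)oxy]-7-methyl-9-[tri(propan-2-yl)silyl]non-1-en-8-yn-4-yl]-4-(1,1-dimethoxyethyl)-6-[(2S)-1-[(2R,3S,4R)-4-(hydroxymethyl)-5-oxo-3-(prop-2-en-1-yl)oxolan-2-yl]propan-2-yl]-2H-pyran-2-one (not isolated) | O=C1OC([C@@H](C)C[C@H]2OC(=O)[C@@H](CO)[C@@H]2CC=C)=CC(C(C)(OC)OC)=C1[C@H](CC=C)[C@@H](O[Si](C)(C)C(C)(C)C)C[C@H](C)C#C[Si](C(C)C)(C(C)C)C(C)C | intermediate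
26 | 4-acetyl-3-[(4S,5S,7S)-5-[(tert-butyldimethylsilyl)oxy]-7-methyl-9-[tri(propan-2-yl)silyl]non-1-en-8-yn-4-yl]-6-[(2S)-1-[(2R,3S,4R)-4-(hydroxymethyl)-5-oxo-3-(prop-2-en-1-yl)oxolan-2-yl]propan-2-yl]-2H-pyran-2-one | O=C1OC([C@@H](C)C[C@H]2OC(=O)[C@@H](CO)[C@@H]2CC=C)=CC(C(C)=O)=C1[C@H](CC=C)[C@@H](O[Si](C)(C)C(C)(C)C)C[C@H](C)C#C[Si](C(C)C)(C(C)C)C(C)C | intermediate
27 | cycloadduct: 2-oxabicyclo[2.2.2]oct-5-en-3-one (bridge C12(=O)–O from C11 to C1', C2'=C3' with acetyl on C3') fused at C1'–C5' to a cycloheptane carrying the C10' methyl and the trans-fused 3-(hydroxymethyl)-γ-lactone at C7'–C8'; C11 bears the (4S,5S,7S)-5-[(tert-butyldimethylsilyl)oxy]-7-methyl-9-[tri(propan-2-yl)silyl]non-1-en-8-yn-4-yl chain; C5'–H on the side of the lactone bridge | OC[C@@H]1C(=O)O[C@@H]2C[C@H](C)[C@@]34OC(=O)[C@@](C[C@@H]3C[C@@H]12)(C(C(C)=O)=C4)[C@H](CC=C)[C@@H](O[Si](C)(C)C(C)(C)C)C[C@H](C)C#C[Si](C(C)C)(C(C)C)C(C)C | intermediate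
28 | 27 without both silyl groups: free C8 hydroxyl (as alkoxide) and terminal alkyne on the bridged lactone (not isolated) | OC[C@@H]1C(=O)O[C@@H]2C[C@H](C)[C@@]34OC(=O)[C@@](C[C@@H]3C[C@@H]12)(C(C(C)=O)=C4)[C@H](CC=C)[C@@H](O)C[C@H](C)C#C | intermediate
29 | spiro-lactone diol enyne: C12 esterified by O–C8 (cis-disubstituted γ-lactone, spiro at C11 of the cyclohexene), free tertiary C1'–OH, C7 allyl, C8 (2S)-2-methylbut-3-yn-1-yl, upper trans-fused lactone with C11'–CH2OH | OC[C@@H]1C(=O)O[C@@H]2C[C@H](C)[C@]3(O)C=C(C(C)=O)[C@]4(C[C@@H]3C[C@@H]12)C(=O)O[C@@H](C[C@H](C)C#C)[C@H]4CC=C | intermediate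
30 | but-3-en-2-one | C=CC(C)=O | starting material
31 | 13'-hydroxy-11',13'-dihydro derivative of the target (11'R; CH–CH2OH in place of the exocyclic methylene of the upper lactone) | OC[C@@H]1C(=O)O[C@@H]2C[C@H](C)[C@]3(O)C=C(C(C)=O)[C@]4(C[C@@H]3C[C@@H]12)C(=O)O[C@H]1C[C@H](C)C(/C=C/C(C)=O)=CC[C@H]14 | intermediate
32 | 13'-O-methanesulfonate of 31 (not isolated) | CS(=O)(=O)OC[C@@H]1C(=O)O[C@@H]2C[C@H](C)[C@]3(O)C=C(C(C)=O)[C@]4(C[C@@H]3C[C@@H]12)C(=O)O[C@H]1C[C@H](C)C(/C=C/C(C)=O)=CC[C@H]14 | intermediate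
33 | CNP0168949.5 | C=C1C(=O)O[C@@H]2C[C@H](C)[C@]3(O)C=C(C(C)=O)[C@]4(C[C@@H]3C[C@@H]12)C(=O)O[C@H]1C[C@H](C)C(/C=C/C(C)=O)=CC[C@H]14 | target

**Count and risks**

Total step count: 20. Longest linear sequence: 17 steps (steps 1, 3–7, 10–20).

Steps most likely to fail:

Step 17. The two pyrone faces may not be told apart well enough, or closure of the seven-membered ring may be so slow that cycloaddition to the silylated alkyne and loss of CO2 from the adduct compete. The fallback closes the lower ring first, which consumes the alkyne and makes the face-selecting C7 substituent rigid. It sets out from 26: AgF in MeOH then dilute HCl should remove the C-silyl group to give the terminal-alkyne pyrone F1. Ring-closing enyne metathesis (second-generation Grubbs catalyst, ethylene, CH2Cl2, 40 °C) should then give the cycloheptenyl pyrone F2. Heating as in step 17 should give the cycloadduct F3. Cross-metathesis with 30 (second-generation Hoveyda–Grubbs catalyst) should give the dienone cycloadduct F4. Bu4NF then removes the silyl ether and triggers the acyl transfer, and the route is rejoined at 31.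

Step 16. Under π-acid activation, 5-exo closure or attack by a ketal oxygen may compete with 6-endo attack by the ester carbonyl. The fallback sets out from 24: TMSOTf and 2,6-lutidine followed by aqueous work-up should cleave the tert-butyl ester to the free enynoic acid F5 (carboxyl cis to the alkyne). Catalytic ZnBr2 in THF should then lactonise the acid in the 6-endo mode, and the route is rejoined at 25.

Step 19. Cross-metathesis of the allyl group with the vinyl ketone, or sequestration of the catalyst by the diol, may outrun ring closure. The fallback sets out from 29: ring-closing enyne metathesis alone (second-generation Grubbs catalyst under ethylene) should give the vinylcycloheptene diol F6. A separate cross-metathesis with 30 then rejoins the route at 31.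

Further compounds
F1 | step 17 | 4-acetyl-3-[(4S,5S,7S)-5-[(tert-butyldimethylsilyl)oxy]-7-methylnon-1-en-8-yn-4-yl]-6-[(2S)-1-[(2R,3S,4R)-4-(hydroxymethyl)-5-oxo-3-(prop-2-en-1-yl)oxolan-2-yl]propan-2-yl]-2H-pyran-2-one | O=C1OC([C@@H](C)C[C@H]2OC(=O)[C@@H](CO)[C@@H]2CC=C)=CC(C(C)=O)=C1[C@H](CC=C)[C@@H](O[Si](C)(C)C(C)(C)C)C[C@H](C)C#C
F2 | step 17 | 4-acetyl-3-[(1S,2S,4S)-2-[(tert-butyldimethylsilyl)oxy]-5-ethenyl-4-methylcyclohept-5-en-1-yl]-6-[(2S)-1-[(2R,3S,4R)-4-(hydroxymethyl)-5-oxo-3-(prop-2-en-1-yl)oxolan-2-yl]propan-2-yl]-2H-pyran-2-one | O=C1OC([C@@H](C)C[C@H]2OC(=O)[C@@H](CO)[C@@H]2CC=C)=CC(C(C)=O)=C1[C@@H]3CC=C(C=C)[C@@H](C)C[C@@H]3O[Si](C)(C)C(C)(C)C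
F3 | step 17 | cycloadduct of F2: bridged lactone as in 27 with C11 bearing the (1S,2S,4S)-2-[(tert-butyldimethylsilyl)oxy]-5-ethenyl-4-methylcyclohept-5-en-1-yl ring | OC[C@@H]1C(=O)O[C@@H]2C[C@H](C)[C@@]34OC(=O)[C@@](C[C@@H]3C[C@@H]12)(C(C(C)=O)=C4)[C@@H]5CC=C(C=C)[C@@H](C)C[C@@H]5O[Si](C)(C)C(C)(C)C
F4 | step 17 | F3 with an (E)-3-oxobut-1-en-1-yl group in place of the ethenyl group | OC[C@@H]1C(=O)O[C@@H]2C[C@H](C)[C@@]34OC(=O)[C@@](C[C@@H]3C[C@@H]12)(C(C(C)=O)=C4)[C@@H]5CC=C(/C=C/C(C)=O)[C@@H](C)C[C@@H]5O[Si](C)(C)C(C)(C)C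
F5 | step 16 | (2E,6S)-2-[(4S,5S,7S)-5-[(tert-butyldimethylsilyl)oxy]-7-methyl-9-[tri(propan-2-yl)silyl]non-1-en-8-yn-4-yl]-3-(1,1-dimethoxyethyl)-7-[(2R,3S,4R)-4-(hydroxymethyl)-5-oxo-3-(prop-2-en-1-yl)oxolan-2-yl]-6-methylhept-2-en-4-ynoic acid | OC(=O)/C([C@H](CC=C)[C@@H](O[Si](C)(C)C(C)(C)C)C[C@H](C)C#C[Si](C(C)C)(C(C)C)C(C)C)=C(\C#C[C@@H](C)C[C@H]1OC(=O)[C@@H](CO)[C@@H]1CC=C)C(C)(OC)OC
F6 | step 19 | 31 with an ethenyl group in place of the (E)-3-oxobut-1-en-1-yl group (vinylcycloheptene diol) | OC[C@@H]1C(=O)O[C@@H]2C[C@H](C)[C@]3(O)C=C(C(C)=O)[C@]4(C[C@@H]3C[C@@H]12)C(=O)O[C@H]1C[C@H](C)C(C=C)=CC[C@H]14
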